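Remark on the chemistry: the target is taken in the open form drawn (free C6 hydroxyl beside the free C12 acid, free C15 aldehyde), so acid is kept mild once both are unmasked. Eudesmane numbering (C1–C15; α = face opposite the C14 methyl) is used for every intermediate, cyclic or not.

## The problem

Compound 33 is a trans-fused eudesmane: ring A (C1–C5, C10) and ring B (C5–C10) share the C5–C10 bond, with the angular methyl C14 on quaternary C10 and H5 on the opposite face. It has seven stereocentres (C1, C4, C5, C6, C7, C8, C10), six of them contiguous from C4 around ring B to C8. Apart from C14 every substituent is equatorial, so the oxygen at C1, C6 and C8, the C7 side chain and the C4 formyl group can be reached under thermodynamic or substrate control. The quaternary C10 and its trans relation to C5 cannot be corrected later and must be fixed when the C–C bonds are made. One centre can be relayed: C4 can direct C5, C5 can direct C10, the resulting trans appendages at C5 and C10 fix the ring fusion, and the fused chair then governs C6, C7, C1 and C8. The molecule is fragile: it has two acrylate-type Michael acceptors, an enolisable aldehyde at C4, a C8 ester that forbids late hydrolysis, a C6 hydroxyl/C12 acid pair that can close to the 6,12-lactone under acid, and a C11=C13 bond that would move into conjugation if it existed while C8 is still a ketone. The structure opens up because C5 and C10 are the β- and α-carbons of a 2-methylcyclohex-2-enone whose carbonyl is the C1 oxygen, so the two bonds that attach ring B to ring A, C5–C6 and C9–C10, can be made one after the other across enone 6.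

## Retrosynthesis

**End game (33 ⇐ 32 ⇐ 31 ⇐ 30).** The last bonds cut are the three O–Si bonds of 32, so that the final operation is a fluoride desilylation that touches neither the ester, the acid nor the aldehyde. Before that, the C15 aldehyde is traced to its 4-methoxybenzyl ether in 30 through alcohol 31. C15 is oxidised after C12 because the chlorite oxidation that makes the acid would also consume a C15 aldehyde. What is asked of these steps is only chemoselectivity; no stereocentre changes.

**Acrylic acid (30 ⇐ 29 ⇐ 28 ⇐ 27).** The C11=C13 bond is cut by an aldehyde α-methylenation, and the acid is traced to enal 29 and further to the primary triethylsilyl ether at C12 in 27. The usual alternative, α-methylenation of a 6,12-lactone, would leave a lactone to be opened in the presence of the C8 ester, so it was set aside. A primary triethylsilyl ether is chosen at C12 because a Swern oxidation converts it directly into the aldehyde while secondary triethylsilyl ethers, the tert-butyldimethylsilyl ether and the 4-methoxybenzyl ether survive. The methylene must be introduced only after C8 is no longer a ketone.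

**C8 ester and C8 carbinol (27 ⇐ 23 + 26; 23 ⇐ 22 ⇐ 21).** Cutting the ester C–O bond gives alcohol 23 and the silyl-protected acid 26, which is two steps from commercial ester 24. The 8α (equatorial) hydroxyl is traced to ketone 22. Hydride reagents would approach C8 from the α face, away from the syn-axial C14 methyl, and give the axial alcohol, so the forward step has to be a reduction under thermodynamic control. The C6 hydroxyl is silylated before the reduction (together with C1–OH, 22 ⇐ 21) so that only C8–OH is free when the acyl group arrives.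

**Ring B (21 ⇐ 20).** The C6–C7 bond is cut by a retro-aldol. Against cutting C7–C8 or C8–C9, this cut places the new hydroxyl exactly at C6, uses a ketone at C8 that is needed anyway, and is regiochemically unambiguous: of the possible enolates of 20 only the one at C7 can reach the C6 aldehyde through a six-membered ring. The precursor is monocyclic and has four stereocentres fewer on ring B. The forward reaction must stop at the ketol and deliver 6α-OH and the 7β side chain, both equatorial.

**Keto aldehyde (20 ⇐ 18 ⇐ 16 ⇐ 15).** The C6 aldehyde is the ozonolysis product of a vinyl group and the C8 ketone the hydration product of an internal alkyne C7≡C8. The hydration is made regioselective by the C1 hydroxyl of 16, which can reach C8 by a five-membered closure. This is why the C1 ketone of 15 is reduced first; the reduction also sets 1β-OH on a conformationally biased cyclohexanone.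

**Key disconnection (15 ⇐ 6 + 13 + 12).** Cutting C5–C6 and C9–C10 of 15 gives enone 6, vinylmagnesium bromide 13 and propargylic bromide 12. No other pair of cuts removes both ring-B attachments and the quaternary centre at once while leaving a single stereocentre (C4) in the precursor. The forward step must add vinyl trans to the C4 substituent and then alkylate C10 trans to the new vinyl group.

**Fragments (6 ⇐ 5 ⇐ 3 + 4, 3 ⇐ 2 ⇐ 1; 12 ⇐ 10 ⇐ 8 ⇐ 7).** Enone 6 is opened at C5=C10 (aldol condensation) and at C3–C4 (catalytic enantioselective Michael addition of aldehyde 3 to enone 4), which makes C4 the only centre that needs an external chiral source. Aldehyde 3 comes from diol 1 by way of 2. Bromide 12 comes from alkynol 7 by silylation, hydroxymethylation of the acetylide (the C8–C9 bond) and bromination.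

## Roads not taken

**Alternative 1:** cut C5–C10 transannularly and go back to a ten-membered carbocycle carrying a 1,10-epoxide and a C4=C5 alkene. In the forward step a Lewis acid opens the epoxide at C10, the alkene attacks through C5, and loss of a C15 proton gives A1, the allyl ester of a 1β-hydroxy-eudesma-4(15),11(13)-dien-12-oic acid with the C6 and C8 oxygens silylated.
- Merits: one step creates the ring fusion, C5, C10 and the 1β-hydroxyl in the natural sense, and A1 already carries the acrylate and every ring-B substituent. From A1 the remaining path is shorter than the one that follows 15 in the chosen plan.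
- Weak points for this target: the medium ring with its C6–C7–C8 stereotriad, defined alkene geometry and epoxide is itself a long synthesis. The allylic C6 silyloxy group lowers the nucleophilicity of the alkene and complicates the reactive conformation. Proton loss can go to more than one position. C15 emerges as an exocyclic methylene, so the 4α-formyl group would need anti-Markovnikov hydration in the presence of the acrylate, oxidation and probably epimerisation.
- Against the better late-stage economy of A1, the chosen plan offers a precursor made in four steps and a relay in which each new centre is set by its neighbour.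

**Alternative 2:** cut C7–C8 by a carbonyl-ene reaction. A Lewis acid activates a C8 aldehyde, the trisubstituted C7=C11 alkene attacks through C7 while a C13 hydrogen passes to oxygen, and ring B closes to A2, an 8α-hydroxy-7β-isopropenyl trans-decalin.
- Merits: C7 and C8 arise together through an all-equatorial chair, and the 8α-hydroxyl appears free and ready for acylation. In this respect A2 is better than the chosen plan, which needs a thermodynamically controlled ketone reduction at C8.
- Weak points: C6 must be a preformed carbinol centre on an open chain next to the reacting alkene, with no ring to control its formation. An allylic silyl ether is both deactivating and prone to ionise under the Lewis acid, which also threatens the 4-methoxybenzyl ether. The isopropenyl group must then be turned into the acrylic acid by allylic C–H oxidation and two further oxidations on an advanced intermediate.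
- The chosen plan sets C6 during ring closure under thermodynamic control and carries C12 as an oxygenated carbon from the start. Ring A would have to be made in much the same way in both plans, so the overall length is comparable.

**Alternative 3:** cut C5–C10 and C3–C4 by an intramolecular Diels–Alder reaction. An (E)-enal (C4=C5) and a 2-siloxydiene (C10=C1–C2=C3) in one chain, tethered through C6–C9, combine to give A3, a trans-fused decalin with a C1 silyl enol ether and the 4α-formyl group.
- Merits: both rings and C4, C5 and C10 form in one step, and C15 is already at the aldehyde level. In ring construction this is more convergent than the chosen plan.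
- Weak points: the open-chain precursor must carry the C6–C7–C8 stereotriad and a diene terminus of defined geometry bearing the C14 methyl, which means a long linear synthesis. The cycloaddition creates a quaternary centre, and its endo/exo and facial selectivity rest on the tether substituents. Afterwards the enol ether must become 1β-OH by hydrolysis and reduction next to a more reactive, epimerisable aldehyde, which costs protection steps.
- The chosen plan builds the rings one at a time but from simple achiral pieces, with each selectivity resting on a well-understood cyclohexane bias.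

Key step: step 8

**Step 1**
Reactants: 1 propane-1,3-diol
Product: 2 3-(4-methoxybenzyloxy)propan-1-ol
Conditions: NaH (1 equiv), 4-methoxybenzyl chloride (1 equiv), Bu4NI (cat.), THF, 0 °C to rt, diol in excess
Reagents that add atoms: 4-methoxybenzyl chloride, COc1ccc(CCl)cc1
Why: Williamson ether synthesis; an excess of the cheap diol should favour monoalkylation.

**Step 2**
Reactants: 2 3-(4-methoxybenzyloxy)propan-1-ol
Product: 3 3-(4-methoxybenzyloxy)propanal
Conditions: TEMPO (10 mol %), PhI(OAc)2, CH2Cl2, rt
Reagents that add atoms: none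
Why: Nitroxyl-catalysed alcohol oxidation stops at the aldehyde; the near-neutral medium should avoid β-elimination of the alkoxide.

**Step 3**
Reactants: 3 3-(4-methoxybenzyloxy)propanal; 4 pent-1-en-3-one
Product: 5 (S)-2-[(4-methoxybenzyloxy)methyl]-5-oxoheptanal
Conditions: (S)-α,α-diphenylprolinol trimethylsilyl ether (10 mol %), ethyl 3,4-dihydroxybenzoate (20 mol %), neat, 4 °C
Reagents that add atoms: none
Why: Enamine-catalysed Michael addition of an aldehyde to a vinyl ketone. The diphenyl(silyloxy)methyl group of the (S)-catalyst shields one face of the E-enamine, so the enone should add to the other face and set C4 as (S) in 5, which becomes (R) in 6.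

**Step 4**
Reactants: 5 (S)-2-[(4-methoxybenzyloxy)methyl]-5-oxoheptanal
Product: 6 (R)-4-[(4-methoxybenzyloxy)methyl]-2-methylcyclohex-2-en-1-one
Conditions: LiOH·H2O (0.3 equiv), i-PrOH, rt
Reagents that add atoms: none
Why: Intramolecular aldol condensation (6-enolendo), the second stage of a Robinson-type annulation. The mild base and short exposure are chosen to limit racemisation at C4 and loss of the β-alkoxy group.

**Step 5**
Reactants: 7 but-3-yn-1-ol
Product: 8 (but-3-yn-1-yloxy)triethylsilane
Conditions: Et3SiCl, imidazole, CH2Cl2, 0 °C to rt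
Reagents that add atoms: chlorotriethylsilane, CC[Si](Cl)(CC)CC
Why: Standard silylation of a primary alcohol; the triethylsilyl group is chosen because step 18 oxidises it directly.

**Step 6**
Reactants: 8 (but-3-yn-1-yloxy)triethylsilane
Product: 10 5-(triethylsilyloxy)pent-2-yn-1-ol, via lithium acetylide 9 (not isolated)
Conditions: n-BuLi, THF, −78 °C; then (CH2O)n, −78 °C to rt; H2O
Reagents that add atoms: formaldehyde (as paraformaldehyde), C=O
Why: Acetylide addition to formaldehyde makes the C8–C9 bond and gives the propargylic alcohol.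

**Step 7**
Reactants: 10 5-(triethylsilyloxy)pent-2-yn-1-ol
Product: 12 1-bromo-5-(triethylsilyloxy)pent-2-yne, via mesylate 11 (not isolated)
Conditions: MsCl, Et3N, THF, −20 °C; then LiBr, 0 °C to rt
Reagents that add atoms: lithium bromide, [Li+].[Br-]
Why: Sulfonylation followed by SN2 displacement with bromide; the acid-free conditions keep the primary silyl ether.

**Step 8**
Reactants: 6 (R)-4-[(4-methoxybenzyloxy)methyl]-2-methylcyclohex-2-en-1-one; 13 vinylmagnesium bromide; 12 1-bromo-5-(triethylsilyloxy)pent-2-yne
Product: 15 (2R,3S,4R)-4-[(4-methoxybenzyloxy)methyl]-2-methyl-2-[5-(triethylsilyloxy)pent-2-yn-1-yl]-3-vinylcyclohexan-1-one, via bromomagnesium enolate 14 (not isolated)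
Conditions: CuBr·SMe2 (10 mol %), 13 (1.2 equiv), THF, −78 to −40 °C; then HMPA (4 equiv), 12 (1.5 equiv), −78 to 0 °C
Reagents that add atoms: none
Why: Copper-catalysed 1,4-addition of a Grignard reagent followed by C-alkylation of the regiodefined enolate, the classical conjugate addition–enolate trapping of cyclohexenones. The vinylcopper species formed by transmetalation complexes the enone, adds at C5 (through a trivalent copper intermediate) and reductively eliminates to give enolate 14, whose double bond lies only between C1 and C10. C5 is set by C4: the CH2OPMB group blocks its own face of the half-chair, so axial attack trans to it should give the 4,5-trans product. In 14 the vinyl group turns pseudoaxial to avoid allylic 1,2-strain with the C10 methyl, so C10 should attack bromide 12 (SN2 at the propargylic CH2) through a chair-like transition state on the face opposite the vinyl group; C10 is thus set by C5, with vinyl and methyl cis. The step forms C5–C6 and C9–C10 and closes no ring, so no mode of closure applies. It needs 1,4- over 1,2-addition (secured by copper), C- over O-alkylation and SN2 over SN2′ attack (a soft tetrasubstituted enolate and a primary propargylic bromide), and no proton transfer that would move the enolate to C2 (reactive electrophile, HMPA, low temperature).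

**Step 9**
Reactants: 15 (2R,3S,4R)-4-[(4-methoxybenzyloxy)methyl]-2-methyl-2-[5-(triethylsilyloxy)pent-2-yn-1-yl]-3-vinylcyclohexan-1-one
Product: 16 (1R,2R,3S,4R)-4-[(4-methoxybenzyloxy)methyl]-2-methyl-2-[5-(triethylsilyloxy)pent-2-yn-1-yl]-3-vinylcyclohexan-1-ol
Conditions: NaBH4, THF/MeOH, −20 to 0 °C
Reagents that add atoms: none
Why: Borohydride reduction of a cyclohexanone. The chair with C4, C5 and the propargyl group equatorial and C14 axial is strongly preferred, and axial hydride attack from the α face should give the equatorial 1β-alcohol, cis to C14.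

**Step 10**
Reactants: 16 (1R,2R,3S,4R)-4-[(4-methoxybenzyloxy)methyl]-2-methyl-2-[5-(triethylsilyloxy)pent-2-yn-1-yl]-3-vinylcyclohexan-1-ol
Product: 18 (1R,2R,3S,4R)-4-[(4-methoxybenzyloxy)methyl]-2-methyl-2-[2-oxo-5-(triethylsilyloxy)pentyl]-3-vinylcyclohexan-1-ol, via bicyclic enol ether 17 (not isolated)
Conditions: Ph3PAuNTf2 (2 mol %), THF/H2O (10:1), rt
Reagents that add atoms: water, O
Why: Gold-catalysed intramolecular hydroalkoxylation of the alkyne (5-exo-dig, anti addition) followed by hydrolysis of the enol ether, in effect a hydroxyl-directed alkyne hydration. The C1 oxygen can reach only C8 through a five-membered ring, and the quaternary C10 favours that closure.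

**Step 11**
Reactants: 18 (1R,2R,3S,4R)-4-[(4-methoxybenzyloxy)methyl]-2-methyl-2-[2-oxo-5-(triethylsilyloxy)pentyl]-3-vinylcyclohexan-1-ol
Product: 20 (1S,2R,3R,6R)-3-hydroxy-6-[(4-methoxybenzyloxy)methyl]-2-methyl-2-[2-oxo-5-(triethylsilyloxy)pentyl]cyclohexane-1-carbaldehyde, via ozonide 19 (not isolated)
Conditions: O3 (to the first persistent blue), CH2Cl2, −78 °C; then PPh3, −78 °C to rt
Reagents that add atoms: ozone, [O-][O+]=O
Why: Ozonolysis with reductive work-up; the monosubstituted alkene reacts far faster than the anisyl ring. The aldehyde is used crude to protect C5.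

**Step 12**
Reactants: 20 (1S,2R,3R,6R)-3-hydroxy-6-[(4-methoxybenzyloxy)methyl]-2-methyl-2-[2-oxo-5-(triethylsilyloxy)pentyl]cyclohexane-1-carbaldehyde
Product: 21 1β,6α-dihydroxy-15-(4-methoxybenzyloxy)-12-(triethylsilyloxy)-13-nor-4βH,5αH,7αH-eudesman-8-one
Conditions: DBU (1 equiv), CH2Cl2, 0 °C to rt
Reagents that add atoms: none
Why: Intramolecular aldol addition (6-enolendo-exo-trig); only the C7 enolate can reach C6 through a six-membered ring, and closure between the trans-diequatorial C5 and C10 appendages gives the trans-decalin. Under reversible conditions C6–OH should settle equatorial (α), since an axial hydroxyl would be syn-diaxial to C14, and the C7 side chain should equilibrate to equatorial (β) through the enol.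

**Step 13**
Reactants: 21 1β,6α-dihydroxy-15-(4-methoxybenzyloxy)-12-(triethylsilyloxy)-13-nor-4βH,5αH,7αH-eudesman-8-one
Product: 22 15-(4-methoxybenzyloxy)-1β,6α,12-tris(triethylsilyloxy)-13-nor-4βH,5αH,7αH-eudesman-8-one
Conditions: Et3SiOTf (2.5 equiv), 2,6-lutidine, CH2Cl2, −78 °C
Reagents that add atoms: triethylsilyl trifluoromethanesulfonate, CC[Si](CC)(CC)OS(=O)(=O)C(F)(F)F
Why: Silylation of both secondary alcohols with a silyl triflate; the low temperature and hindered base should prevent retro-aldol cleavage and enol silylation.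

**Step 14**
Reactants: 22 15-(4-methoxybenzyloxy)-1β,6α,12-tris(triethylsilyloxy)-13-nor-4βH,5αH,7αH-eudesman-8-one
Product: 23 15-(4-methoxybenzyloxy)-1β,6α,12-tris(triethylsilyloxy)-13-nor-4βH,5αH,7αH-eudesman-8α-ol
Conditions: SmI2 (3 equiv), H2O, Et3N, THF, 0 °C
Reagents that add atoms: none
Why: Single-electron ketone reduction of the dissolving-metal type, which gives the thermodynamically preferred alcohol. The oxygen-bound samarium avoids the position syn-diaxial to C14, so protonation at carbon should be axial and leave 8α-OH equatorial.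

**Step 15**
Reactants: 24 ethyl 2-(hydroxymethyl)acrylate
Product: 25 ethyl 2-[(tert-butyldimethylsilyloxy)methyl]acrylate
Conditions: t-BuMe2SiCl, imidazole, CH2Cl2, rt
Reagents that add atoms: tert-butyldimethylsilyl chloride, CC(C)(C)[Si](C)(C)Cl
Why: Standard silylation of a primary allylic alcohol; this silyl ether survives the Swern step that removes the triethylsilyl group at C12.

**Step 16**
Reactants: 25 ethyl 2-[(tert-butyldimethylsilyloxy)methyl]acrylate
Product: 26 2-[(tert-butyldimethylsilyloxy)methyl]acrylic acid
Conditions: LiOH, THF/H2O, 0 °C to rt; then 1 M HCl to pH 4, 0 °C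
Reagents that add atoms: lithium hydroxide, [Li+].[OH-]
Why: Saponification of an unhindered ethyl ester; the cold, brief acidification keeps the silyl ether.

**Step 17**
Reactants: 23 15-(4-methoxybenzyloxy)-1β,6α,12-tris(triethylsilyloxy)-13-nor-4βH,5αH,7αH-eudesman-8α-ol; 26 2-[(tert-butyldimethylsilyloxy)methyl]acrylic acid
Product: 27 8α-{2-[(tert-butyldimethylsilyloxy)methyl]acryloyloxy}-15-(4-methoxybenzyloxy)-1β,6α,12-tris(triethylsilyloxy)-13-nor-4βH,5αH,7αH-eudesmane
Conditions: EDCI, DMAP, CH2Cl2, 0 °C to rt
Reagents that add atoms: none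
Why: Steglich esterification of the only free hydroxyl, with retention at C8.

**Step 18**
Reactants: 27 8α-{2-[(tert-butyldimethylsilyloxy)methyl]acryloyloxy}-15-(4-methoxybenzyloxy)-1β,6α,12-tris(triethylsilyloxy)-13-nor-4βH,5αH,7αH-eudesmane
Product: 28 8α-{2-[(tert-butyldimethylsilyloxy)methyl]acryloyloxy}-15-(4-methoxybenzyloxy)-1β,6α-bis(triethylsilyloxy)-13-nor-4βH,5αH,7αH-eudesman-12-al
Conditions: (COCl)2 (4 equiv), DMSO (8 equiv), CH2Cl2, −78 to −30 °C; then Et3N, to 0 °C
Reagents that add atoms: none
Why: Swern oxidation applied directly to a primary triethylsilyl ether. The activated sulfoxide cleaves the unhindered primary O–Si bond and oxidises the carbinol, while secondary triethylsilyl ethers, the tert-butyldimethylsilyl ether and the 4-methoxybenzyl ether are known to survive.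

**Step 19**
Reactants: 28 8α-{2-[(tert-butyldimethylsilyloxy)methyl]acryloyloxy}-15-(4-methoxybenzyloxy)-1β,6α-bis(triethylsilyloxy)-13-nor-4βH,5αH,7αH-eudesman-12-al
Product: 29 8α-{2-[(tert-butyldimethylsilyloxy)methyl]acryloyloxy}-15-(4-methoxybenzyloxy)-1β,6α-bis(triethylsilyloxy)-4βH,5αH,7αH-eudesm-11(13)-en-12-al
Conditions: Eschenmoser's salt, Et3N, CH2Cl2, rt
Reagents that add atoms: N,N-dimethylmethyleneiminium iodide, C=[N+](C)C.[I-]
Why: Mannich reaction at the only aldehyde α-CH2 followed by β-elimination of the amine gives the 2-substituted acrolein. C8 is no longer a ketone, so the new alkene has no reason to move into the ring.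

**Step 20**
Reactants: 29 8α-{2-[(tert-butyldimethylsilyloxy)methyl]acryloyloxy}-15-(4-methoxybenzyloxy)-1β,6α-bis(triethylsilyloxy)-4βH,5αH,7αH-eudesm-11(13)-en-12-al
Product: 30 8α-{2-[(tert-butyldimethylsilyloxy)methyl]acryloyloxy}-15-(4-methoxybenzyloxy)-1β,6α-bis(triethylsilyloxy)-4βH,5αH,7αH-eudesm-11(13)-en-12-oic acid
Conditions: NaClO2, NaH2PO4, 2-methylbut-2-ene, t-BuOH/H2O, 0 °C to rt
Reagents that add atoms: sodium chlorite, [Na+].[O-]Cl=O
Why: Pinnick oxidation converts enals into acrylic acids without touching alkenes or ethers; C15 is still an ether and is safe.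

**Step 21**
Reactants: 30 8α-{2-[(tert-butyldimethylsilyloxy)methyl]acryloyloxy}-15-(4-methoxybenzyloxy)-1β,6α-bis(triethylsilyloxy)-4βH,5αH,7αH-eudesm-11(13)-en-12-oic acid
Product: 31 8α-{2-[(tert-butyldimethylsilyloxy)methyl]acryloyloxy}-15-hydroxy-1β,6α-bis(triethylsilyloxy)-4βH,5αH,7αH-eudesm-11(13)-en-12-oic acid
Conditions: DDQ, CH2Cl2/pH 7 buffer, 0 °C
Reagents that add atoms: none
Why: Oxidative cleavage of a 4-methoxybenzyl ether by hydride abstraction; silyl ethers, the acid and the electron-poor alkenes are inert to it.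

**Step 22**
Reactants: 31 8α-{2-[(tert-butyldimethylsilyloxy)methyl]acryloyloxy}-15-hydroxy-1β,6α-bis(triethylsilyloxy)-4βH,5αH,7αH-eudesm-11(13)-en-12-oic acid
Product: 32 8α-{2-[(tert-butyldimethylsilyloxy)methyl]acryloyloxy}-15-oxo-1β,6α-bis(triethylsilyloxy)-4βH,5αH,7αH-eudesm-11(13)-en-12-oic acid
Conditions: Dess–Martin periodinane, NaHCO3, CH2Cl2, 0 °C to rt
Reagents that add atoms: none
Why: Dess–Martin oxidation of the only free alcohol; the formyl group is already in its stable equatorial (4α) orientation, so epimerisation is not a concern.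

**Step 23**
Reactants: 32 8α-{2-[(tert-butyldimethylsilyloxy)methyl]acryloyloxy}-15-oxo-1β,6α-bis(triethylsilyloxy)-4βH,5αH,7αH-eudesm-11(13)-en-12-oic acid
Product: 33 (1R,4R,5S,6R,7S,8S,10R)-1,6-dihydroxy-8-[2-(hydroxymethyl)acryloyloxy]-15-oxoeudesm-11(13)-en-12-oic acid
Conditions: HF·pyridine, excess pyridine, THF, 0 °C to rt; work-up at pH 5–6
Reagents that add atoms: none
Why: Fluoride-mediated cleavage of two secondary triethylsilyl ethers and one primary tert-butyldimethylsilyl ether. The buffered reagent leaves the ester, both Michael acceptors and the aldehyde alone and should keep the C6 hydroxyl/C12 acid pair open.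

## Compound list

1 | propane-1,3-diol | OCCCO | starting material
2 | 3-(4-methoxybenzyloxy)propan-1-ol | OCCCOCc1ccc(OC)cc1 | intermediate
3 | 3-(4-methoxybenzyloxy)propanal | O=CCCOCc1ccc(OC)cc1 | intermediate
4 | pent-1-en-3-one | CCC(=O)C=C | starting material
5 | (S)-2-[(4-methoxybenzyloxy)methyl]-5-oxoheptanal | O=C[C@H](COCc1ccc(OC)cc1)CCC(=O)CC | intermediate
6 | (R)-4-[(4-methoxybenzyloxy)methyl]-2-methylcyclohex-2-en-1-one | CC1=C[C@H](COCc2ccc(OC)cc2)CCC1=O | intermediate
7 | but-3-yn-1-ol | C#CCCO | starting material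
8 | (but-3-yn-1-yloxy)triethylsilane | C#CCCO[Si](CC)(CC)CC | intermediate
9 | [4-(triethylsilyloxy)but-1-yn-1-yl]lithium | [Li]C#CCCO[Si](CC)(CC)CC | intermediate (not isolated)
10 | 5-(triethylsilyloxy)pent-2-yn-1-ol | OCC#CCCO[Si](CC)(CC)CC | intermediate
11 | 5-(triethylsilyloxy)pent-2-yn-1-yl methanesulfonate | CS(=O)(=O)OCC#CCCO[Si](CC)(CC)CC | intermediate (not isolated)
12 | 1-bromo-5-(triethylsilyloxy)pent-2-yne | BrCC#CCCO[Si](CC)(CC)CC | intermediate
13 | vinylmagnesium bromide | C=C[Mg]Br | starting material
14 | bromomagnesium (3S,4R)-4-[(4-methoxybenzyloxy)methyl]-2-methyl-3-vinylcyclohex-1-en-1-olate | Br[Mg]OC1=C(C)[C@@H](C=C)[C@H](COCc2ccc(OC)cc2)CC1 | intermediate (not isolated)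
15 | (2R,3S,4R)-4-[(4-methoxybenzyloxy)methyl]-2-methyl-2-[5-(triethylsilyloxy)pent-2-yn-1-yl]-3-vinylcyclohexan-1-one | O=C1CC[C@@H](COCc2ccc(OC)cc2)[C@H](C=C)[C@@]1(C)CC#CCCO[Si](CC)(CC)CC | intermediate
16 | (1R,2R,3S,4R)-4-[(4-methoxybenzyloxy)methyl]-2-methyl-2-[5-(triethylsilyloxy)pent-2-yn-1-yl]-3-vinylcyclohexan-1-ol | O[C@@H]1CC[C@@H](COCc2ccc(OC)cc2)[C@H](C=C)[C@@]1(C)CC#CCCO[Si](CC)(CC)CC | intermediate
17 | (Z)-5-[(4-methoxybenzyloxy)methyl]-3a-methyl-2-[3-(triethylsilyloxy)propylidene]-4-vinyloctahydrobenzofuran (trans-fused; C1 oxygen closed onto C8, ring centres as in 16) | O1[C@@H]2CC[C@@H](COCc3ccc(OC)cc3)[C@H](C=C)[C@@]2(C)C/C1=C/CCO[Si](CC)(CC)CC | intermediate (not isolated)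
18 | (1R,2R,3S,4R)-4-[(4-methoxybenzyloxy)methyl]-2-methyl-2-[2-oxo-5-(triethylsilyloxy)pentyl]-3-vinylcyclohexan-1-ol | O[C@@H]1CC[C@@H](COCc2ccc(OC)cc2)[C@H](C=C)[C@@]1(C)CC(=O)CCCO[Si](CC)(CC)CC | intermediate
19 | ozonide of 18: the vinyl group replaced by a 1,2,4-trioxolan-3-yl group (both epimers at the trioxolane carbon) | O[C@@H]1CC[C@@H](COCc2ccc(OC)cc2)[C@H](C3OOCO3)[C@@]1(C)CC(=O)CCCO[Si](CC)(CC)CC | intermediate (not isolated)
20 | (1S,2R,3R,6R)-3-hydroxy-6-[(4-methoxybenzyloxy)methyl]-2-methyl-2-[2-oxo-5-(triethylsilyloxy)pentyl]cyclohexane-1-carbaldehyde | O[C@@H]1CC[C@@H](COCc2ccc(OC)cc2)[C@H](C=O)[C@@]1(C)CC(=O)CCCO[Si](CC)(CC)CC | intermediate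
21 | 1β,6α-dihydroxy-15-(4-methoxybenzyloxy)-12-(triethylsilyloxy)-13-nor-4βH,5αH,7αH-eudesman-8-one (trans-decalin; C15 α, side chain β, C14 β) | O=C1C[C@]2(C)[C@@H]([C@@H](O)[C@@H]1CCO[Si](CC)(CC)CC)[C@H](COCc3ccc(OC)cc3)CC[C@H]2O | intermediate
22 | 15-(4-methoxybenzyloxy)-1β,6α,12-tris(triethylsilyloxy)-13-nor-4βH,5αH,7αH-eudesman-8-one | O=C1C[C@]2(C)[C@@H]([C@@H](O[Si](CC)(CC)CC)[C@@H]1CCO[Si](CC)(CC)CC)[C@H](COCc3ccc(OC)cc3)CC[C@H]2O[Si](CC)(CC)CC | intermediate
23 | 15-(4-methoxybenzyloxy)-1β,6α,12-tris(triethylsilyloxy)-13-nor-4βH,5αH,7αH-eudesman-8α-ol | O[C@H]1C[C@]2(C)[C@@H]([C@@H](O[Si](CC)(CC)CC)[C@@H]1CCO[Si](CC)(CC)CC)[C@H](COCc3ccc(OC)cc3)CC[C@H]2O[Si](CC)(CC)CC | intermediate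
24 | ethyl 2-(hydroxymethyl)acrylate | C=C(CO)C(=O)OCC | starting material
25 | ethyl 2-[(tert-butyldimethylsilyloxy)methyl]acrylate | C=C(CO[Si](C)(C)C(C)(C)C)C(=O)OCC | intermediate
26 | 2-[(tert-butyldimethylsilyloxy)methyl]acrylic acid | C=C(CO[Si](C)(C)C(C)(C)C)C(=O)O | intermediate
27 | 8α-{2-[(tert-butyldimethylsilyloxy)methyl]acryloyloxy}-15-(4-methoxybenzyloxy)-1β,6α,12-tris(triethylsilyloxy)-13-nor-4βH,5αH,7αH-eudesmane | C=C(CO[Si](C)(C)C(C)(C)C)C(=O)O[C@H]1C[C@]2(C)[C@@H]([C@@H](O[Si](CC)(CC)CC)[C@@H]1CCO[Si](CC)(CC)CC)[C@H](COCc3ccc(OC)cc3)CC[C@H]2O[Si](CC)(CC)CC | intermediate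
28 | 8α-{2-[(tert-butyldimethylsilyloxy)methyl]acryloyloxy}-15-(4-methoxybenzyloxy)-1β,6α-bis(triethylsilyloxy)-13-nor-4βH,5αH,7αH-eudesman-12-al | C=C(CO[Si](C)(C)C(C)(C)C)C(=O)O[C@H]1C[C@]2(C)[C@@H]([C@@H](O[Si](CC)(CC)CC)[C@@H]1CC=O)[C@H](COCc3ccc(OC)cc3)CC[C@H]2O[Si](CC)(CC)CC | intermediate
29 | 8α-{2-[(tert-butyldimethylsilyloxy)methyl]acryloyloxy}-15-(4-methoxybenzyloxy)-1β,6α-bis(triethylsilyloxy)-4βH,5αH,7αH-eudesm-11(13)-en-12-al | C=C(CO[Si](C)(C)C(C)(C)C)C(=O)O[C@H]1C[C@]2(C)[C@@H]([C@@H](O[Si](CC)(CC)CC)[C@@H]1C(=C)C=O)[C@H](COCc3ccc(OC)cc3)CC[C@H]2O[Si](CC)(CC)CC | intermediate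
30 | 8α-{2-[(tert-butyldimethylsilyloxy)methyl]acryloyloxy}-15-(4-methoxybenzyloxy)-1β,6α-bis(triethylsilyloxy)-4βH,5αH,7αH-eudesm-11(13)-en-12-oic acid | C=C(CO[Si](C)(C)C(C)(C)C)C(=O)O[C@H]1C[C@]2(C)[C@@H]([C@@H](O[Si](CC)(CC)CC)[C@@H]1C(=C)C(=O)O)[C@H](COCc3ccc(OC)cc3)CC[C@H]2O[Si](CC)(CC)CC | intermediate
31 | 8α-{2-[(tert-butyldimethylsilyloxy)methyl]acryloyloxy}-15-hydroxy-1β,6α-bis(triethylsilyloxy)-4βH,5αH,7αH-eudesm-11(13)-en-12-oic acid | C=C(CO[Si](C)(C)C(C)(C)C)C(=O)O[C@H]1C[C@]2(C)[C@@H]([C@@H](O[Si](CC)(CC)CC)[C@@H]1C(=C)C(=O)O)[C@H](CO)CC[C@H]2O[Si](CC)(CC)CC | intermediate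
32 | 8α-{2-[(tert-butyldimethylsilyloxy)methyl]acryloyloxy}-15-oxo-1β,6α-bis(triethylsilyloxy)-4βH,5αH,7αH-eudesm-11(13)-en-12-oic acid | C=C(CO[Si](C)(C)C(C)(C)C)C(=O)O[C@H]1C[C@]2(C)[C@@H]([C@@H](O[Si](CC)(CC)CC)[C@@H]1C(=C)C(=O)O)[C@H](C=O)CC[C@H]2O[Si](CC)(CC)CC | intermediate
33 | (1R,4R,5S,6R,7S,8S,10R)-1,6-dihydroxy-8-[2-(hydroxymethyl)acryloyloxy]-15-oxoeudesm-11(13)-en-12-oic acid (1β,6α-dihydroxy, 8α-acyloxy, 4α-formyl, 5α-H, 7β side chain, 10β-methyl) | C=C(CO)C(=O)O[C@H]1C[C@]2(C)[C@@H]([C@@H](O)[C@@H]1C(=C)C(=O)O)[C@H](C=O)CC[C@H]2O | target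

## Step count and uncertain steps

Total: 23 steps. Longest linear sequence: 18 steps (steps 1–4, 8–14, 17–23).

**Step 8 (key step).** The hindered bromomagnesium enolate may alkylate slowly, which would allow proton transfer to move the enolate toward C2, consumption of 12 by residual Grignard reagent, or erosion of the trans selectivity. Fallback, from 6: the conjugate addition is run with Me3SiCl present and the trimethylsilyl enol ether F1 is isolated. MeLi in THF then releases the regiodefined lithium enolate F2, which is alkylated with 12 in THF/HMPA to return to 15.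

**Step 10.** The C1 oxygen may close on C7 (6-endo) instead of C8, the gold-activated alkyne may be attacked by the C5 vinyl group (1,6-enyne cycloisomerisation), or adventitious acid may remove the primary triethylsilyl group. Fallback, from 16: silylation with (HMe2Si)2NH gives the hydrodimethylsilyl ether F3. Platinum-catalysed intramolecular syn-hydrosilylation (Pt2(dvds)3, dvds = 1,3-divinyltetramethyldisiloxane, zerovalent platinum; 6-exo-dig) places silicon on C8 in the cyclic alkenylsiloxane F4. Tamao–Fleming oxidation (H2O2, KF, KHCO3) then gives 18.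

**Step 12.** The ketol may dehydrate to the enone, or C5 of 20 may epimerise before closure and lead to cis-fused material. Fallback, from 20: the condensation is driven on purpose (pyrrolidinium acetate, warm benzene) to the eudesm-6-en-8-one F5. Weitz–Scheffer epoxidation (t-BuOOH, DBU) on the α face, away from C14, gives the 6α,7α-epoxy ketone F6. Reductive opening of the C7–O bond with SmI2 (THF/MeOH, −90 °C) gives 21.

**Step 14.** Facial control may be insufficient if protonation or hydrogen-atom transfer to the C8 radical or anion occurs before it equilibrates, which would give the axial 8β-alcohol. Fallback, from 22: LiBH(s-Bu)3 delivers hydride on purpose from the equatorial side to give the 8β-alcohol F7. A Mitsunobu esterification with 26 (PPh3, DIAD) then inverts C8 and arrives directly at 27.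

**Step 23.** Acid-catalysed lactonisation of the freed C6 hydroxyl onto the C12 acid may occur, the hindered C1 and C6 silyl ethers may cleave slowly, or the C15 aldehyde may form a hemiacetal with the C6 hydroxyl. Fallback, from 32: the acid is masked as the allyl ester F8 (allyl bromide, KHCO3, DMF), desilylation with buffered HF·pyridine gives the triol ester F9, and the allyl group is removed last under neutral conditions (Pd(PPh3)4, zerovalent palladium, with PhSiH3) to give 33.

## Further compounds

F1 | step 8 | {(3S,4R)-4-[(4-methoxybenzyloxy)methyl]-2-methyl-3-vinylcyclohex-1-en-1-yloxy}trimethylsilane | C[Si](C)(C)OC1=C(C)[C@@H](C=C)[C@H](COCc2ccc(OC)cc2)CC1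
F2 | step 8 | lithium (3S,4R)-4-[(4-methoxybenzyloxy)methyl]-2-methyl-3-vinylcyclohex-1-en-1-olate | [Li]OC1=C(C)[C@@H](C=C)[C@H](COCc2ccc(OC)cc2)CC1
F3 | step 10 | hydrodimethylsilyl ether of 16 at the C1 oxygen | [H][Si](C)(C)O[C@@H]1CC[C@@H](COCc2ccc(OC)cc2)[C@H](C=C)[C@@]1(C)CC#CCCO[Si](CC)(CC)CC
F4 | step 10 | cyclic alkenylsiloxane from 6-exo-dig hydrosilylation of F3 (1-oxa-2-silacyclohexane fused at C1/C10, silicon on C8, syn addition) | C[Si]1(C)O[C@@H]2CC[C@@H](COCc3ccc(OC)cc3)[C@H](C=C)[C@@]2(C)C\C1=C/CCO[Si](CC)(CC)CC
F5 | step 12 | 1β-hydroxy-15-(4-methoxybenzyloxy)-12-(triethylsilyloxy)-13-nor-4βH,5αH-eudesm-6-en-8-one | O=C1C[C@]2(C)[C@@H](C=C1CCO[Si](CC)(CC)CC)[C@H](COCc3ccc(OC)cc3)CC[C@H]2O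
F6 | step 12 | 6α,7α-epoxy-1β-hydroxy-15-(4-methoxybenzyloxy)-12-(triethylsilyloxy)-13-nor-4βH,5αH-eudesman-8-one | O=C1C[C@]2(C)[C@@H]([C@H]3O[C@]31CCO[Si](CC)(CC)CC)[C@H](COCc4ccc(OC)cc4)CC[C@H]2O
F7 | step 14 | 15-(4-methoxybenzyloxy)-1β,6α,12-tris(triethylsilyloxy)-13-nor-4βH,5αH,7αH-eudesman-8β-ol | O[C@@H]1C[C@]2(C)[C@@H]([C@@H](O[Si](CC)(CC)CC)[C@@H]1CCO[Si](CC)(CC)CC)[C@H](COCc3ccc(OC)cc3)CC[C@H]2O[Si](CC)(CC)CC
F8 | step 23 | allyl ester of 32 | C=C(CO[Si](C)(C)C(C)(C)C)C(=O)O[C@H]1C[C@]2(C)[C@@H]([C@@H](O[Si](CC)(CC)CC)[C@@H]1C(=C)C(=O)OCC=C)[C@H](C=O)CC[C@H]2O[Si](CC)(CC)CC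
F9 | step 23 | allyl ester of 33 | C=C(CO)C(=O)O[C@H]1C[C@]2(C)[C@@H]([C@@H](O)[C@@H]1C(=C)C(=O)OCC=C)[C@H](C=O)CC[C@H]2O
A1 | alternative 1 | allyl 6α-(tert-butyldimethylsilyloxy)-1β-hydroxy-8α-(triethylsilyloxy)-5αH,7αH-eudesma-4(15),11(13)-dien-12-oate | CC[Si](CC)(CC)O[C@H]1C[C@]2(C)[C@@H]([C@@H](O[Si](C)(C)C(C)(C)C)[C@@H]1C(=C)C(=O)OCC=C)C(=C)CC[C@H]2O
A2 | alternative 2 | 1β,6α-bis(tert-butyldimethylsilyloxy)-15-(4-methoxybenzyloxy)-4βH,5αH,7αH-eudesm-11(13)-en-8α-ol (7β-isopropenyl) | O[C@H]1C[C@]2(C)[C@@H]([C@@H](O[Si](C)(C)C(C)(C)C)[C@@H]1C(C)=C)[C@H](COCc3ccc(OC)cc3)CC[C@H]2O[Si](C)(C)C(C)(C)C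
A3 | alternative 3 | 1,6α-bis(tert-butyldimethylsilyloxy)-12-(4-methoxybenzyloxy)-8α-(triethylsilyloxy)-4βH,5αH,7αH-eudesma-1,11(13)-dien-15-al | CC[Si](CC)(CC)O[C@H]1C[C@]2(C)[C@@H]([C@@H](O[Si](C)(C)C(C)(C)C)[C@@H]1C(=C)COCc3ccc(OC)cc3)[C@H](C=O)CC=C2O[Si](C)(C)C(C)(C)C
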